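The benzene ring is built last. Ring carbons C1(OH), C2(OMe), C3(OMe) and C4(OH) are the four carbons of dimethyl squarate. C5(CH3)=C6(hexaprenyl) comes from a trisubstituted alkenyl anion. The C1–C4 segment is locally symmetric, so either alkene carbon may carry the metal and regiochemistry never needs control when the ring is made. The key step heats a 4-alkenyl-4-hydroxy-2,3-dimethoxycyclobutenone. The four-membered ring opens to a dienylketene, the six-membered ring closes, and enolisation gives the free hydroquinone without any redox or deprotection step. The alkenyl iodide precursor comes from all-E hexaprenyl bromide (two farnesyl halves joined through a sulfone) and a propynyl Grignard reagent.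

Key step: step 12

Assumption: the commercial farnesol and farnesyl bromide are taken as the isomerically pure (2E,6E) grades, since four of the five E alkenes of the target are inherited from them.

Step 1
Reactants: 1 (2E,6E)-farnesol
Product: 2 (2E,6E)-farnesyl tert-butyldimethylsilyl (TBS) ether
Conditions: TBSCl, imidazole, CH2Cl2, 0 °C to rt
Reagents that add atoms: TBSCl, CC(C)(C)[Si](C)(C)Cl
Why: Imidazole-promoted silylation of a primary allylic alcohol is routine, and the TBS ether is chosen because it survives SeO2, sulfone carbanions, LiBHEt3 and zerovalent palladium, which an allylic ester would not.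

Step 2
Reactants: 2 (2E,6E)-farnesyl TBS ether
Product: 4 (2E,6E,10E)-12-hydroxyfarnesyl TBS ether, via 12-oxo enal 3 (not isolated)
Conditions: SeO2 (0.1 equiv), salicylic acid (0.1 equiv), t-BuOOH (3 equiv), CH2Cl2, 0 °C to rt, stopped at partial conversion with recovery of 2; then NaBH4, EtOH, 0 °C
Reagents that add atoms: t-BuOOH, CC(C)(C)OO; SeO2 (oxygen carrier), O=[Se]=O
Why: The Riley allylic oxidation in its catalytic SeO2/t-BuOOH form (ene reaction, then [2,3]-sigmatropic shift) attacks the most electron-rich and least hindered alkene, the terminal isopropylidene, and oxygenates the methyl group trans to the chain, which fixes the E geometry of prenyl unit 3, while NaBH4 returns the over-oxidised portion 3 to alcohol 4.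

Step 3
Reactants: 4 (2E,6E,10E)-12-hydroxyfarnesyl TBS ether
Product: 6 (2E,6E,10E)-12-bromofarnesyl TBS ether (fragment 1; prenyl units 1 to 3), via allylic mesylate 5 (not isolated)
Conditions: MsCl, Et3N, CH2Cl2, −40 °C; then LiBr in THF, −40 to 0 °C
Reagents that add atoms: LiBr, [Li+].[Br-]
Why: Mesylation followed by SN2 displacement with bromide under cold, non-acidic conditions converts the primary allylic alcohol without allylic transposition, E/Z leakage or loss of the silyl ether.

Step 4
Reactants: 7 (2E,6E)-farnesyl bromide
Product: 8 (2E,6E)-farnesyl p-tolyl sulfone (fragment 2; prenyl units 4 to 6)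
Conditions: p-TolSO2Na, DMF, 0 °C to rt
Reagents that add atoms: p-TolSO2Na (sodium p-toluenesulfinate), Cc1ccc(cc1)S(=O)[O-].[Na+]
Why: SN2 S-alkylation of the ambident sulfinate anion by a primary allylic bromide in a dipolar aprotic solvent places sulfur on the primary carbon and leaves the alkene geometry untouched.

Step 5
Reactants: 8 (2E,6E)-farnesyl p-tolyl sulfone; 6 (2E,6E,10E)-12-bromofarnesyl TBS ether
Product: 10 all-E C30 TBS ether bearing the p-tolylsulfonyl group on C1 of prenyl unit 4 (racemic), via lithiated sulfone 9 (not isolated)
Conditions: 8, n-BuLi (1.05 equiv), THF–DMPU (4:1), −78 °C; then 6, −78 to −20 °C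
Reagents that add atoms: none
Why: Alkylation of a sulfone-stabilised allyl anion (Biellmann/Julia-type head-to-tail prenyl coupling) takes place at the carbon alpha to sulfur by SN2 attack on the primary allylic bromide, so both neighbouring alkenes keep position and geometry, and the new sulfonyl-bearing stereocentre forms as a racemate that is deleted in step 6.

Step 6
Reactants: 10 C30 sulfone TBS ether
Product: 11 all-E hexaprenyl TBS ether
Conditions: PdCl2(dppp) (5 mol %), LiBHEt3 (2.5 equiv), THF, 0 °C
Reagents that add atoms: none
Why: In this palladium-catalysed hydride substitution of an allylic sulfone, zerovalent palladium formed in situ ionises the C–S bond and hydride goes to the less substituted terminus of the π-allyl complex, a method established on polyprenyl sulfones that preserves alkene position and E geometry better than dissolving-metal reduction and does not ionise the allylic silyl ether.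

Step 7
Reactants: 11 all-E hexaprenyl TBS ether
Product: 12 all-E hexaprenol
Conditions: Bu4NF, THF, 0 °C to rt
Reagents that add atoms: none
Why: Fluoride-driven Si–O cleavage is a standard desilylation and does not affect the six isolated alkenes.

Step 8
Reactants: 12 all-E hexaprenol
Product: 13 all-E hexaprenyl bromide (used crude)
Conditions: PBr3 (0.4 equiv), Et2O, −10 °C, dark
Reagents that add atoms: PBr3, BrP(Br)Br
Why: Bromination of a primary allylic alcohol with PBr3 through a phosphite ester and SN2 displacement is the usual access to polyprenyl bromides, and low temperature, short contact and omission of chromatography limit allylic rearrangement and E/Z erosion.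

Step 9
Reactants: 13 all-E hexaprenyl bromide; 14 1-propynylmagnesium bromide (THF solution)
Product: 15 (5E,9E,13E,17E,21E)-6,10,14,18,22,26-hexamethylheptacosa-5,9,13,17,21,25-hexaen-2-yne (skipped enyne)
Conditions: CuBr·SMe2 (10 mol %), 14 (1.3 equiv), THF, 0 °C to rt
Reagents that add atoms: none
Why: Copper-catalysed cross-coupling of an alkynyl Grignard reagent with an allylic halide gives the 1,4-enyne by attack at the primary alpha carbon because the gamma carbon is fully substituted, and the weakly basic acetylide at or below ambient temperature does not isomerise the skipped enyne.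

Step 10
Reactants: 15 skipped enyne
Product: 17 (2E,5E,9E,13E,17E,21E)-2-iodo-6,10,14,18,22,26-hexamethylheptacosa-2,5,9,13,17,21,25-heptaene, via alkenylzirconocene chloride 16 (not isolated)
Conditions: Cp2Zr(H)Cl (1.3 equiv), THF, rt, dark; then I2 (1.3 equiv) in THF, −20 °C
Reagents that add atoms: I2, [I][I]
Why: Hydrozirconation with Cp2Zr(H)Cl adds H and Zr syn across the alkyne much faster than across trisubstituted alkenes, with zirconium preferring the methyl-bearing carbon, and iodinolysis of the C–Zr bond proceeds with retention, while material of the opposite regiochemistry need not be removed because it leads to the same arene.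

Step 11
Reactants: 17 (E)-alkenyl iodide; 18 dimethyl squarate
Product: 21 4-hydroxy-2,3-dimethoxy-4-[(2E,5E,9E,13E,17E,21E)-6,10,14,18,22,26-hexamethylheptacosa-2,5,9,13,17,21,25-heptaen-2-yl]cyclobut-2-en-1-one (racemic), via alkenyllithium 19 (not isolated), via lithium alkoxide 20 (not isolated)
Conditions: 17, t-BuLi (2.05 equiv), Et2O, −78 °C; cannulated slowly into 18 (1.3 equiv), THF, −78 °C; sat. aq NH4Cl at −78 °C; rapid cold chromatography, stored at −20 °C
Reagents that add atoms: none
Why: Iodine–lithium exchange with two equivalents of t-BuLi is fast and stereoretentive at −78 °C and places lithium trans to the doubly allylic CH2 so that proton transfer is slow, alkenyllithiums are known to add 1,2 to one of the two equivalent carbonyl groups of squaric esters, inverse addition into excess 18 suppresses a second addition, and the carbinol stereocentre forms racemic and vanishes in step 12.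

Step 12
Reactants: 21 4-alkenyl-4-hydroxy-2,3-dimethoxycyclobutenone
Product: 24 ubiquinol-6, via dienylketene 22 (not isolated), via cyclohexa-2,4-dienone 23 (not isolated)
Conditions: degassed toluene (0.01 M), 110 °C, Ar; concentration and chromatography with Ar-sparged solvents
Reagents that add atoms: none
Why: Heating breaks the C1–C4 bond of the cyclobutenone in a conrotatory 4π electrocyclic opening to dienylketene 22, whose ketene carbon (old C1) then bonds to the alkene CH carbon (future C6) in a disrotatory 6π electrocyclisation that closes the only six-membered ring as dienone 23, and enolisation of the C6–H gives both phenols of 24 at once. This is the Moore rearrangement, the known thermal ring expansion of squarate-derived 4-alkenyl-4-hydroxycyclobutenones to hydroquinones. The selectivity required is torquoselectivity, because only the ketene with the alkenyl group turned inward can cyclise, and it is secured by the C4 hydroxyl, the stronger donor, which rotates outward. Regiochemistry is not an issue because C1(OH), C2(OMe), C3(OMe) and C4(OH) form a locally symmetric set, so methyl and hexaprenyl may end on either of C5 and C6. No stereocentre survives, since the carbinol carbon of 21 becomes sp2 on opening and the sp3 carbon of 23 is erased on aromatisation, while the E geometry of the reacting alkene points the chain outward in the closure and the unconjugated chain alkenes stay inert at 110 °C. High dilution prevents capture of the ketene by phenolic product, and rigorous exclusion of oxygen keeps the product at the hydroquinone level.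

Compound list
1 | (2E,6E)-farnesol | CC(C)=CCC/C(C)=C/CC/C(C)=C/CO | starting material
2 | (2E,6E)-farnesyl TBS ether | CC(C)=CCC/C(C)=C/CC/C(C)=C/CO[Si](C)(C)C(C)(C)C | intermediate
3 | (2E,6E,10E)-12-(TBS-oxy)-2,6,10-trimethyldodeca-2,6,10-trienal (not isolated) | O=C/C(C)=C/CC/C(C)=C/CC/C(C)=C/CO[Si](C)(C)C(C)(C)C | intermediate
4 | (2E,6E,10E)-12-hydroxyfarnesyl TBS ether | OC/C(C)=C/CC/C(C)=C/CC/C(C)=C/CO[Si](C)(C)C(C)(C)C | intermediate
5 | methanesulfonate of 4 (not isolated) | CS(=O)(=O)OC/C(C)=C/CC/C(C)=C/CC/C(C)=C/CO[Si](C)(C)C(C)(C)C | intermediate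
6 | (2E,6E,10E)-12-bromofarnesyl TBS ether (fragment 1) | BrC/C(C)=C/CC/C(C)=C/CC/C(C)=C/CO[Si](C)(C)C(C)(C)C | intermediate
7 | (2E,6E)-farnesyl bromide | CC(C)=CCC/C(C)=C/CC/C(C)=C/CBr | starting material
8 | (2E,6E)-farnesyl p-tolyl sulfone (fragment 2) | CC(C)=CCC/C(C)=C/CC/C(C)=C/CS(=O)(=O)c1ccc(C)cc1 | intermediate
9 | alpha-lithiated farnesyl p-tolyl sulfone (not isolated) | CC(C)=CCC/C(C)=C/CC/C(C)=C/C([Li])S(=O)(=O)c1ccc(C)cc1 | intermediate
10 | all-E C30 TBS ether with p-tolylsulfonyl on C1 of prenyl unit 4 (racemic) | CC(C)=CCC/C(C)=C/CC/C(C)=C/C(C/C(C)=C/CC/C(C)=C/CC/C(C)=C/CO[Si](C)(C)C(C)(C)C)S(=O)(=O)c1ccc(C)cc1 | intermediate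
11 | all-E hexaprenyl TBS ether | CC(C)=CCC/C(C)=C/CC/C(C)=C/CC/C(C)=C/CC/C(C)=C/CC/C(C)=C/CO[Si](C)(C)C(C)(C)C | intermediate
12 | all-E hexaprenol, (2E,6E,10E,14E,18E)-3,7,11,15,19,23-hexamethyltetracosa-2,6,10,14,18,22-hexaen-1-ol | CC(C)=CCC/C(C)=C/CC/C(C)=C/CC/C(C)=C/CC/C(C)=C/CC/C(C)=C/CO | intermediate
13 | all-E hexaprenyl bromide | CC(C)=CCC/C(C)=C/CC/C(C)=C/CC/C(C)=C/CC/C(C)=C/CC/C(C)=C/CBr | intermediate
14 | 1-propynylmagnesium bromide | CC#C[Mg]Br | starting material
15 | (5E,9E,13E,17E,21E)-6,10,14,18,22,26-hexamethylheptacosa-5,9,13,17,21,25-hexaen-2-yne | CC#CC/C=C(\C)CC/C=C(\C)CC/C=C(\C)CC/C=C(\C)CC/C=C(\C)CCC=C(C)C | intermediate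
16 | (E)-alkenylzirconocene chloride, Zr on C2 and trans to the chain CH2 (not isolated; Cp rings written sigma-bonded) | Cl[Zr](C1C=CC=C1)(C1C=CC=C1)/C(C)=C/C/C=C(\C)CC/C=C(\C)CC/C=C(\C)CC/C=C(\C)CC/C=C(\C)CCC=C(C)C | intermediate
17 | (2E,5E,9E,13E,17E,21E)-2-iodo-6,10,14,18,22,26-hexamethylheptacosa-2,5,9,13,17,21,25-heptaene | I/C(C)=C/C/C=C(\C)CC/C=C(\C)CC/C=C(\C)CC/C=C(\C)CC/C=C(\C)CCC=C(C)C | intermediate
18 | dimethyl squarate (3,4-dimethoxycyclobut-3-ene-1,2-dione) | COC1=C(OC)C(=O)C1=O | starting material
19 | alkenyllithium from 17, configuration retained (not isolated) | [Li]/C(C)=C/C/C=C(\C)CC/C=C(\C)CC/C=C(\C)CC/C=C(\C)CC/C=C(\C)CCC=C(C)C | intermediate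
20 | lithium alkoxide of 21 (racemic, not isolated) | COC1=C(OC)C(O[Li])(/C(C)=C/C/C=C(\C)CC/C=C(\C)CC/C=C(\C)CC/C=C(\C)CC/C=C(\C)CCC=C(C)C)C1=O | intermediate
21 | 4-alkenyl-4-hydroxy-2,3-dimethoxycyclobut-2-en-1-one (racemic carbinol, E alkene at the ring) | COC1=C(OC)C(O)(/C(C)=C/C/C=C(\C)CC/C=C(\C)CC/C=C(\C)CC/C=C(\C)CC/C=C(\C)CCC=C(C)C)C1=O | intermediate
22 | dienylketene, central C=C Z with the alkenyl group cis to the ketenyl carbon (not isolated) | O=C=C(OC)/C(OC)=C(O)\C(C)=C\C/C=C(\C)CC/C=C(\C)CC/C=C(\C)CC/C=C(\C)CC/C=C(\C)CCC=C(C)C | intermediate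
23 | 6-hexaprenyl-4-hydroxy-2,3-dimethoxy-5-methylcyclohexa-2,4-dien-1-one (racemic, not isolated) | O=C1C(OC)=C(OC)C(O)=C(C)C1C/C=C(\C)CC/C=C(\C)CC/C=C(\C)CC/C=C(\C)CC/C=C(\C)CCC=C(C)C | intermediate
24 | ubiquinol-6, 2,3-dimethoxy-5-methyl-6-(all-E-hexaprenyl)benzene-1,4-diol | COc1c(O)c(C)c(C/C=C(\C)CC/C=C(\C)CC/C=C(\C)CC/C=C(\C)CC/C=C(\C)CCC=C(C)C)c(O)c1OC | target

Total step count: 12. Longest linear sequence: 11 steps (1 to 24 through steps 1 to 3 and 5 to 12; step 4 is the only branch). Step 2 is expected to be the least efficient step. It is early, uses cheap material and allows recycling of 2, so it is not counted among the three below.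

Steps most likely to fail

Step 11. What may go wrong:
- proton transfer from the doubly allylic CH2 to the alkenyllithium
- incomplete halogen–metal exchange
- a second addition to the squarate
- premature ring opening during isolation

All of these would cost the most valuable intermediate. The fallback sets out from dimethyl squarate 18 and hexaprenol 12 and comes back at 24. It keeps the squarate ring expansion but takes the polyene chain out of the organometallic chemistry. Commercial CH2=C(CH3)MgBr is added to 18 (THF, −78 °C) to give 4-hydroxy-2,3-dimethoxy-4-(prop-1-en-2-yl)cyclobut-2-en-1-one F1. Thermolysis in degassed toluene gives 2,3-dimethoxy-5-methylbenzene-1,4-diol F2. Friedel–Crafts allylation of its only free ring position with 12 (BF3·OEt2, dioxane, rt, Ar) then gives 24. This acid-mediated coupling of the hydroquinone with polyprenols is known, but it may erode the E geometry of prenyl unit 1, which is why it is the second choice.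

Step 10. What may go wrong:
- incomplete hydrometalation with aged reagent
- reaction at chain alkenes when excess reagent is used
- migration of the skipped unsaturation
- protonolysis of the C–Zr bond before iodine arrives
- attack of iodine on the chain alkenes

The fallback sets out from enyne 15 and comes back at iodide 17. Copper-catalysed syn borylcupration and protonation of the alkyne is used (CuCl, PCy3 and NaOt-Bu, each catalytic, with B2pin2 and MeOH in toluene at rt). Unactivated trisubstituted alkenes do not react under these conditions. The product is the chromatographable (Z)-2-(4,4,5,5-tetramethyl-1,3,2-dioxaborolan-2-yl)alk-2-ene F3, and its regiochemistry is again irrelevant. Formation of the boronate with NaOH and slow addition of I2 (THF–H2O, 0 °C) then replaces boron by iodine with retention to give 17.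

Step 12. What may go wrong: autoxidation of the hydroquinone during heating, concentration and chromatography would leave mixtures of two oxidation levels that are hard to purify. The fallback sets out from 21 and comes back at 24. After the same thermolysis the crude material is deliberately oxidised with Ag2O (Et2O, rt) to ubiquinone-6 F4, which is air-stable and can be purified on silica without precautions. A final two-phase reduction with aqueous Na2S2O4 (Et2O–EtOH, Ar) returns 24, which is isolated by phase separation and evaporation under argon with no chromatography at the hydroquinone stage.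

Further compounds
F1 | step 11 | 4-hydroxy-2,3-dimethoxy-4-(prop-1-en-2-yl)cyclobut-2-en-1-one (racemic) | COC1=C(OC)C(O)(C(C)=C)C1=O
F2 | step 11 | 2,3-dimethoxy-5-methylbenzene-1,4-diol | COc1c(O)c(C)cc(O)c1OC
F3 | step 10 | (2Z,5E,9E,13E,17E,21E)-2-(4,4,5,5-tetramethyl-1,3,2-dioxaborolan-2-yl)-6,10,14,18,22,26-hexamethylheptacosa-2,5,9,13,17,21,25-heptaene (boron trans to the chain CH2) | CC1(C)OB(OC1(C)C)/C(C)=C/C/C=C(\C)CC/C=C(\C)CC/C=C(\C)CC/C=C(\C)CC/C=C(\C)CCC=C(C)C
F4 | step 12 | ubiquinone-6, 2,3-dimethoxy-5-methyl-6-(all-E-hexaprenyl)-1,4-benzoquinone | COC1=C(OC)C(=O)C(C/C=C(\C)CC/C=C(\C)CC/C=C(\C)CC/C=C(\C)CC/C=C(\C)CCC=C(C)C)=C(C)C1=O
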